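Readings and results come from a simulation from invented constants; the scatter is artificial.

common to all: free catalyst 0.10 mM
- maple: starting material 0.10 M; second substrate 0.067 M; run made earlier
- cedar: starting material 0.10 M; second substrate 0.15 M; run made earlier
- ash: starting material 0.20 M; second substrate 0.10 M; run made earlier
- flask: starting material 0.10 M; second substrate 0.100 M; time 50 min

| run | time / min | target / % | starting material / % |
|---|---|---|---|
| maple | 0.667 | 21 | 67 |
| maple | 3.00 | 12 | 11 |
| maple | 12.0 | 0 | 0 |
| maple | 60.0 | 0 | 0 |
| cedar | 0.667 | 16 | 76 |
| cedar | 3.00 | 12 | 30 |
| cedar | 12.0 | 0 | 0 |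
| cedar | 60.0 | 0 | 0 |
| ash | 0.667 | 15 | 73 |
| ash | 3.00 | 12 | 17 |
| ash | 12.0 | 3 | 0 |
| ash | 60.0 | 0 | 1 |

(standard deviation of a reading: 2 percentage points)

* time up to 50 min at which target stands highest
* the amount of target, in percent of the starting material charged, at that time

- the earlier runs were read with a standard deviation of 2 percentage points

The easy step came first: how fast starting material fell. Taken as a pseudo-first-order decay, the reading at 3.00 min gave 0.736 min⁻¹ in the maple run and 0.401 min⁻¹ in the cedar run, so in these two runs more second substrate went with slower decay. I put the reciprocals on a straight line in second substrate. That gave the flask a making constant of 0.553 min⁻¹.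

Then I turned to target. When a faster first-order loss trails a slower first-order making, target's share of target plus starting material becomes steady, and that share equals making constant over loss constant. At 3.00 min, the maple run gave a loss constant of 1.41 min⁻¹ and the cedar run 1.40 min⁻¹. I carried making constant over loss constant, the selectivity factor, which was 0.392 for the flask.

Then I drew the flask's curve as an estimate, with both constants held steady. By this reckoning target was to start rising at 0.0553 M min⁻¹. Making was to meet loss at 1.09 min. There target was to stand at 0.392 of the starting material, which put the top at 21.4 % of the charge. I reckoned the tail to halve every 1.25 min, so 50 min allowed 39.9 halvings, and I expected the curve to end at zero.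

The forecast said “Target behaves as an intermediate” and gave 20 % at 1.1 min. Its time was close to mine, and its height was a little lower.

The flask gave 21.8 % at 1.24 min.

    starting material + free catalyst ⇌ catalyst intermediate A (K = 3.70 L mol⁻¹, k = 780 L mol⁻¹ s⁻¹)
    second substrate + free catalyst ⇌ catalyst intermediate B (K = 19.0 L mol⁻¹, k = 440 L mol⁻¹ s⁻¹)
    catalyst intermediate A → free catalyst + target (k = 50.0 s⁻¹)
    2 catalyst intermediate B ⇌ resting dimer (K = 9.40 × 10⁵ L mol⁻¹, k = 2300 L mol⁻¹ s⁻¹)
    target → over-reaction product (k = 0.0220 s⁻¹)
    catalyst intermediate B → free catalyst + second product (k = 130 s⁻¹)

At the best time, target over starting material in the flask stood at 0.419, against my 0.392. The same flask run without the path from target to over-reaction product shows the loss side of the ratio: highest target stood at 100 % instead of 21.8 %. In the neighbour flask with 6.0 × 10⁻⁵ M of free catalyst, I scaled the making constant with the catalyst and held the loss constant, which gave a ratio of 0.235 and a top of 15.1 %. That neighbour flask computed to 15.2 %.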